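The whole plan rests on the C1=C2 alkene of the methylcyclohexene core (C1 bears the methyl group, C2 is the vinylic CH next to C3). This bond carries no stereochemistry, so ring-closing metathesis can form it last among the ring bonds, from an acyclic octa-1,7-diene aldehyde in which C3, C4 and C5 are already set. C5 comes from rhodium-catalyzed asymmetric conjugate arylation, and C3 and C4 are set together by dual iridium/amine-catalyzed α-allylation. After ring closure, the aroyl ring B and the chalcone arm on ring A are attached by aryllithium chemistry, followed by oxidation and removal of eight methoxymethyl groups.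

Key step: step 13

Remarks
- Locants used throughout: cyclohexene C1 (methyl-bearing sp2 carbon), C2 (=CH), C3 (bears ring A, the 2,6-dioxygenated ring that carries the chalcone carbonyl), C4 (bears the aroyl group with ring B), C5 (bears ring C), C6 (CH2). Ring D is the distal chalcone ring. The target is 3S,4R,5S: ring A and the aroyl group are cis, the aroyl group and ring C are trans. MOM = methoxymethyl.
- Assumption: the sense of induction is taken as (R)-binap → 5S in step 4, (S)-amine → 4R and (R)-ligand → 3S in step 12. The two catalysts of step 12 act independently, so the antipode of any of these is substituted if the sense proves opposite.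
- Aldehyde 11 is made once in step 6 and divided between steps 7 and 8.

Step 1
Reactants: 1 4-bromoresorcinol
Product: 2 1-bromo-2,4-bis(methoxymethoxy)benzene
Conditions: MOMCl (2.5 equiv), i-Pr2NEt, CH2Cl2, 0 °C → rt
Reagents that add atoms: chloromethyl methyl ether, COCCl
Why: Double O-alkylation of the phenols (MOM protection) gives acetal ethers that survive bases and organometallics and direct the later lithiations.

Step 2
Reactants: 2 1-bromo-2,4-bis(methoxymethoxy)benzene
Product: 4 2,4-bis(methoxymethoxy)phenylboronic acid, via aryllithium 3 (not isolated)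
Conditions: n-BuLi, THF, −78 °C; B(O-i-Pr)3; aq. NH4Cl
Reagents that add atoms: triisopropyl borate, CC(C)OB(OC(C)C)OC(C)C; water, O
Why: Bromine–lithium exchange outruns ortho-deprotonation at −78 °C, and borylation of the aryllithium followed by mild hydrolysis should give the boronic acid (lithiation–borylation).

Step 3
Reactants: 5 2-methylpenta-1,4-diene; 6 methyl acrylate (3 equiv)
Product: 7 methyl (2E)-5-methylhexa-2,5-dienoate
Conditions: second-generation Hoveyda–Grubbs catalyst (2 mol%), CH2Cl2, 40 °C
Reagents that add atoms: none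
Why: Olefin cross-metathesis of the monosubstituted alkene with the acrylate is E-selective, while the 1,1-disubstituted alkene is too hindered to take part.

Step 4
Reactants: 7 methyl (2E)-5-methylhexa-2,5-dienoate; 4 2,4-bis(methoxymethoxy)phenylboronic acid (2.5 equiv)
Product: 8 methyl (3S)-3-[2,4-bis(methoxymethoxy)phenyl]-5-methylhex-5-enoate
Conditions: [Rh(OH)((R)-binap)]2 (3 mol% Rh), dioxane/H2O 10:1, 35 °C
Reagents that add atoms: none
Why: Hayashi–Miyaura asymmetric 1,4-addition, in which the binap-bound arylrhodium adds to one face of the E-enoate and so sets C5 (S), while the preformed hydroxorhodium–binap dimer transmetalates without added base at low temperature and should not move the skipped diene into conjugation.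

Step 5
Reactants: 8 methyl (3S)-3-[2,4-bis(methoxymethoxy)phenyl]-5-methylhex-5-enoate
Product: 9 (3S)-3-[2,4-bis(methoxymethoxy)phenyl]-5-methylhex-5-enal
Conditions: i-Bu2AlH (1.1 equiv), CH2Cl2, −78 °C; aq. potassium sodium tartrate
Reagents that add atoms: none
Why: Partial ester reduction stops at the aluminium hemiacetal at −78 °C and releases the aldehyde on work-up, leaving the non-acidic C5 center untouched.

Step 6
Reactants: 2 1-bromo-2,4-bis(methoxymethoxy)benzene
Product: 11 3-bromo-2,6-bis(methoxymethoxy)benzaldehyde, via aryllithium 10 (not isolated)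
Conditions: LiN(i-Pr)2, THF, −78 °C; DMF; aq. NH4Cl
Reagents that add atoms: N,N-dimethylformamide, CN(C)C=O
Why: Directed ortho-metalation by the amide base occurs at the position flanked by both MOM ethers without touching the bromide, and formylation gives the aldehyde.

Step 7
Reactants: 11 3-bromo-2,6-bis(methoxymethoxy)benzaldehyde
Product: 12 rac-1-[3-bromo-2,6-bis(methoxymethoxy)phenyl]prop-2-en-1-ol
Conditions: CH2=CHMgBr, THF, −78 → 0 °C; aq. NH4Cl
Reagents that add atoms: vinylmagnesium bromide, C=C[Mg]Br
Why: Grignard 1,2-addition to the aldehyde gives the branched allylic alcohol, and the racemate is acceptable because step 12 is enantioconvergent.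

Step 8
Reactants: 11 3-bromo-2,6-bis(methoxymethoxy)benzaldehyde
Product: 13 rac-1-[3-bromo-2,6-bis(methoxymethoxy)phenyl]-3-methylbutan-1-ol
Conditions: i-BuMgBr (1.3 equiv), THF, −40 → 0 °C; aq. NH4Cl
Reagents that add atoms: isobutylmagnesium bromide, CC(C)C[Mg]Br
Why: Grignard 1,2-addition to the non-enolizable aldehyde, assisted by chelation of magnesium by the ortho MOM ether, installs the isobutyl group, and the aryl bromide does not exchange with an alkylmagnesium halide at this temperature.

Step 9
Reactants: 13 rac-1-[3-bromo-2,6-bis(methoxymethoxy)phenyl]-3-methylbutan-1-ol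
Product: 14 1-bromo-2,4-bis(methoxymethoxy)-3-[(1E)-3-methylbut-1-en-1-yl]benzene
Conditions: Burgess reagent, THF/toluene, 50 °C
Reagents that add atoms: none
Why: Burgess dehydration through the sulfamate ester can only eliminate toward the single β-CH2 and should give the conjugated E-alkene, the Z isomer being disfavoured by the two ortho substituents.

Step 10
Reactants: 15 2,4-dihydroxybenzaldehyde
Product: 16 2,4-bis(methoxymethoxy)benzaldehyde
Conditions: MOMCl (3 equiv), i-Pr2NEt, CH2Cl2, 0 °C → reflux
Reagents that add atoms: chloromethyl methyl ether, COCCl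
Why: MOM protection of both phenols, the hydrogen-bonded ortho one requiring excess reagent and warming.

Step 11
Reactants: 16 2,4-bis(methoxymethoxy)benzaldehyde; 17 diethyl [2-(methoxy(methyl)amino)-2-oxoethyl]phosphonate
Product: 18 (2E)-3-[2,4-bis(methoxymethoxy)phenyl]-N-methoxy-N-methylprop-2-enamide
Conditions: LiCl, DBU, MeCN, rt
Reagents that add atoms: none
Why: Horner–Wadsworth–Emmons olefination under Masamune–Roush conditions gives the E-configured cinnamoyl Weinreb amide.

Step 12
Reactants: 9 (3S)-3-[2,4-bis(methoxymethoxy)phenyl]-5-methylhex-5-enal; 12 rac-1-[3-bromo-2,6-bis(methoxymethoxy)phenyl]prop-2-en-1-ol (1.3 equiv)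
Product: 19 (2R,3S)-3-[3-bromo-2,6-bis(methoxymethoxy)phenyl]-2-[(1S)-1-[2,4-bis(methoxymethoxy)phenyl]-3-methylbut-3-en-1-yl]pent-4-enal
Conditions: [Ir(cod)Cl]2 (3 mol%), (R)-N-(dinaphtho[2,1-d:1',2'-f][1,3,2]dioxaphosphepin-4-yl)dibenzo[b,f]azepine (12 mol%), (S)-α,α-bis[3,5-bis(trifluoromethyl)phenyl]prolinol trimethylsilyl ether (15 mol%), ZnBr2 (7.5 mol%), ClCH2CH2Cl, 25 °C
Reagents that add atoms: none
Why: Stereodivergent dual catalysis (iridium-catalyzed allylic substitution merged with enamine catalysis): both enantiomers of 12 ionize to the same chiral (π-allyl)iridium complex, which the E-enamine of 9 attacks at the aryl-bearing terminus, so that the ligand sets C3 (S), the amine sets C4 (R) and the existing C5 center is only a spectator.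

Step 13
Reactants: 19 (2R,3S)-3-[3-bromo-2,6-bis(methoxymethoxy)phenyl]-2-[(1S)-1-[2,4-bis(methoxymethoxy)phenyl]-3-methylbut-3-en-1-yl]pent-4-enal
Product: 20 (1R,2S,6S)-2-[3-bromo-2,6-bis(methoxymethoxy)phenyl]-6-[2,4-bis(methoxymethoxy)phenyl]-4-methylcyclohex-3-ene-1-carbaldehyde
Conditions: second-generation Grubbs catalyst (5 mol%), CH2Cl2 (0.005 M), 40 °C
Reagents that add atoms: none
Why: Ring-closing olefin metathesis by the Chauvin mechanism: the ruthenium benzylidene first exchanges onto the monosubstituted vinyl group at C2, the new alkylidene undergoes [2+2] cycloaddition with the 1,1-disubstituted methallyl alkene, and cycloreversion expels ethene, so that C1=C2 is the ring-closing bond. The closest known reaction type is ring-closing metathesis of octa-1,7-dienes to 1-methylcyclohexenes that carry an allylic aryl group next to a formyl-bearing carbon. The six-membered carbocycle is closed by metathesis between the two alkene termini with loss of ethene, and no other ring is formed. No stereocenter is created, and C3, C4 and C5 are carried over unchanged because the catalyst is neutral and the C4–H alpha to the aldehyde is not touched. The step needs cyclization to win over oligomerization and over epimerization; this is secured by the three contiguous substituted carbons, which bias the chain toward ring-like conformers, by the absence of any other alkene (the methallyl group cannot homodimerize) and by high dilution.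

Step 14
Reactants: 20 (1R,2S,6S)-2-[3-bromo-2,6-bis(methoxymethoxy)phenyl]-6-[2,4-bis(methoxymethoxy)phenyl]-4-methylcyclohex-3-ene-1-carbaldehyde; 14 1-bromo-2,4-bis(methoxymethoxy)-3-[(1E)-3-methylbut-1-en-1-yl]benzene (1.1 equiv); 18 (2E)-3-[2,4-bis(methoxymethoxy)phenyl]-N-methoxy-N-methylprop-2-enamide (2 equiv)
Product: 24 C4-carbinol of octakis-O-(methoxymethyl)artonin C (3S,4R,5S; carbinol epimers), via aryllithium 21 (not isolated), via lithium alkoxide 22 (not isolated), via dilithio species 23 (not isolated)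
Conditions: 14, t-BuLi (2.2 equiv), THF, −78 °C; 20, −78 °C; t-BuLi (2.1 equiv), −78 °C; 18, −78 → −20 °C; aq. NH4Cl
Reagents that add atoms: none
Why: The ring B aryllithium adds to the aldehyde much faster than it exchanges with the ring A bromide, the resulting lithium alkoxide protects the carbinol while a second bromine–lithium exchange unmasks ring A as a nucleophile, and acylation of this aryllithium by the Weinreb amide (stable chelate, no over-addition) should give the E-chalcone, the two carbinol epimers converging in step 15.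

Step 15
Reactants: 24 C4-carbinol of octakis-O-(methoxymethyl)artonin C
Product: 25 octakis-O-(methoxymethyl)artonin C (3S,4R,5S)
Conditions: Dess–Martin periodinane, CH2Cl2, 0 °C → rt
Reagents that add atoms: none
Why: Dess–Martin oxidation of the secondary benzylic alcohol runs without base, so C4, now alpha to the ketone, should not epimerize and the chalcone and alkenes are untouched.

Step 16
Reactants: 25 octakis-O-(methoxymethyl)artonin C
Product: 26 artonin C
Conditions: Me3SiOTf (16 equiv), 2,2'-bipyridyl (24 equiv), MeCN, 0 °C → rt; then H2O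
Reagents that add atoms: none
Why: Silyl triflate with bipyridyl converts aryl MOM ethers into aryl silyl ethers through N-(methoxymethyl)pyridinium salts and water then frees the phenols, which avoids the Brønsted acid that would promote ketalization of the C4 carbonyl, flavylium formation or phenol-to-alkene cyclization.

Compound list
1 | 4-bromoresorcinol | Oc1ccc(Br)c(O)c1 | starting material
2 | 1-bromo-2,4-bis(methoxymethoxy)benzene | COCOc1ccc(Br)c(OCOC)c1 | intermediate
3 | 2,4-bis(methoxymethoxy)phenyllithium | [Li]c1ccc(OCOC)cc1OCOC | intermediate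
4 | 2,4-bis(methoxymethoxy)phenylboronic acid | OB(O)c1ccc(OCOC)cc1OCOC | intermediate
5 | 2-methylpenta-1,4-diene | C=C(C)CC=C | starting material
6 | methyl acrylate | C=CC(=O)OC | starting material
7 | methyl (2E)-5-methylhexa-2,5-dienoate | C=C(C)C/C=C/C(=O)OC | intermediate
8 | methyl (3S)-3-[2,4-bis(methoxymethoxy)phenyl]-5-methylhex-5-enoate | COC(=O)C[C@@H](c1ccc(OCOC)cc1OCOC)CC(C)=C | intermediate
9 | (3S)-3-[2,4-bis(methoxymethoxy)phenyl]-5-methylhex-5-enal | O=CC[C@@H](c1ccc(OCOC)cc1OCOC)CC(C)=C | intermediate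
10 | 3-bromo-2,6-bis(methoxymethoxy)phenyllithium | [Li]c1c(OCOC)ccc(Br)c1OCOC | intermediate
11 | 3-bromo-2,6-bis(methoxymethoxy)benzaldehyde | O=Cc1c(OCOC)ccc(Br)c1OCOC | intermediate
12 | rac-1-[3-bromo-2,6-bis(methoxymethoxy)phenyl]prop-2-en-1-ol | C=CC(O)c1c(OCOC)ccc(Br)c1OCOC | intermediate
13 | rac-1-[3-bromo-2,6-bis(methoxymethoxy)phenyl]-3-methylbutan-1-ol | CC(C)CC(O)c1c(OCOC)ccc(Br)c1OCOC | intermediate
14 | 1-bromo-2,4-bis(methoxymethoxy)-3-[(1E)-3-methylbut-1-en-1-yl]benzene | CC(C)/C=C/c1c(OCOC)ccc(Br)c1OCOC | intermediate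
15 | 2,4-dihydroxybenzaldehyde | O=Cc1ccc(O)cc1O | starting material
16 | 2,4-bis(methoxymethoxy)benzaldehyde | O=Cc1ccc(OCOC)cc1OCOC | intermediate
17 | diethyl [2-(methoxy(methyl)amino)-2-oxoethyl]phosphonate | CCOP(=O)(CC(=O)N(C)OC)OCC | starting material
18 | (2E)-3-[2,4-bis(methoxymethoxy)phenyl]-N-methoxy-N-methylprop-2-enamide | CON(C)C(=O)/C=C/c1ccc(OCOC)cc1OCOC | intermediate
19 | (2R,3S)-3-[3-bromo-2,6-bis(methoxymethoxy)phenyl]-2-[(1S)-1-[2,4-bis(methoxymethoxy)phenyl]-3-methylbut-3-en-1-yl]pent-4-enal | C=C[C@H](c1c(OCOC)ccc(Br)c1OCOC)[C@H](C=O)[C@@H](c1ccc(OCOC)cc1OCOC)CC(C)=C | intermediate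
20 | (1R,2S,6S)-2-[3-bromo-2,6-bis(methoxymethoxy)phenyl]-6-[2,4-bis(methoxymethoxy)phenyl]-4-methylcyclohex-3-ene-1-carbaldehyde | CC1=C[C@H](c2c(OCOC)ccc(Br)c2OCOC)[C@H](C=O)[C@@H](c2ccc(OCOC)cc2OCOC)C1 | intermediate
21 | 2,4-bis(methoxymethoxy)-3-[(1E)-3-methylbut-1-en-1-yl]phenyllithium | [Li]c1ccc(OCOC)c(/C=C/C(C)C)c1OCOC | intermediate
22 | lithium alkoxide of the carbinol formed from 20 and 21 (ring A still brominated; 3S,4R,5S; carbinol epimers) | CC1=C[C@H](c2c(OCOC)ccc(Br)c2OCOC)[C@H](C(O[Li])c2ccc(OCOC)c(/C=C/C(C)C)c2OCOC)[C@@H](c2ccc(OCOC)cc2OCOC)C1 | intermediate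
23 | dilithio species from 22 (ring A lithiated where the bromine was) | CC1=C[C@H](c2c(OCOC)ccc([Li])c2OCOC)[C@H](C(O[Li])c2ccc(OCOC)c(/C=C/C(C)C)c2OCOC)[C@@H](c2ccc(OCOC)cc2OCOC)C1 | intermediate
24 | C4-carbinol of octakis-O-(methoxymethyl)artonin C (CH(OH) in place of the C4 aroyl C=O; 3S,4R,5S; carbinol epimers) | CC1=C[C@H](c2c(OCOC)ccc(C(=O)/C=C/c3ccc(OCOC)cc3OCOC)c2OCOC)[C@H](C(O)c2ccc(OCOC)c(/C=C/C(C)C)c2OCOC)[C@@H](c2ccc(OCOC)cc2OCOC)C1 | intermediate
25 | octakis-O-(methoxymethyl)artonin C (3S,4R,5S) | CC1=C[C@H](c2c(OCOC)ccc(C(=O)/C=C/c3ccc(OCOC)cc3OCOC)c2OCOC)[C@H](C(=O)c2ccc(OCOC)c(/C=C/C(C)C)c2OCOC)[C@@H](c2ccc(OCOC)cc2OCOC)C1 | intermediate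
26 | artonin C (3S,4R,5S) | CC1=C[C@H](c2c(O)ccc(C(=O)/C=C/c3ccc(O)cc3O)c2O)[C@H](C(=O)c2ccc(O)c(/C=C/C(C)C)c2O)[C@@H](c2ccc(O)cc2O)C1 | target

Total step count: 16.
Longest linear sequence: 9 steps (steps 1, 2, 4, 5, 12, 13, 14, 15, 16, from 4-bromoresorcinol).

Steps most likely to fail

Step 12. The β-branched aldehyde 9 may form its enamine slowly, or the two catalysts may not fully override the C5 center, giving low conversion or poor diastereoselection. The fallback sets C3 and C4 by an Ireland–Claisen rearrangement; it sets out from 8 and 11 and comes back at 19. Aldehyde 11 is olefinated with triethyl phosphonoacetate (LiCl, DBU) to ethyl (2E)-3-[3-bromo-2,6-bis(methoxymethoxy)phenyl]prop-2-enoate F1, which i-Bu2AlH reduces to (2E)-3-[3-bromo-2,6-bis(methoxymethoxy)phenyl]prop-2-en-1-ol F2. Ester 8 is saponified with LiOH to (3S)-3-[2,4-bis(methoxymethoxy)phenyl]-5-methylhex-5-enoic acid F3, and coupling with F2 (EDC, DMAP) gives the cinnamyl ester F4. Enolization with LiN(i-Pr)2 in THF/DMPU at −78 °C and silylation with Me3SiCl give the (Z)-trimethylsilyl ketene acetal F5, in which the α-substituent is cis to the silyloxy group. On warming it rearranges through a chair transition state, with the aryl group and the α-substituent both equatorial, to the trimethylsilyl ester F6. Hydrolysis on work-up gives the (2R,3S) acid F7, which has the 2,3-syn relationship that the cis arrangement at C3 and C4 requires. The C5 center is expected to exert only modest facial control, so the isomer with the opposite sense at C3 and C4 is separated. Reduction with LiAlH4 at 0 °C gives the primary alcohol F8, and Dess–Martin oxidation returns aldehyde 19.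

Step 14. The second halogen–lithium exchange may be followed by protonation of the ring A aryllithium, or the first aryllithium may enolize the hindered aldehyde or attack amide 18, so the chalcone arm is not installed cleanly. The fallback divides the sequence and builds the chalcone by aldol condensation at the carbinol oxidation level, where C4 cannot epimerize; it sets out from 20 and 14 and comes back at 24. Aryllithium 21, made from 14, is added to 20 and the neutral bromo carbinol F9 is isolated. Stille coupling with tributyl(1-ethoxyvinyl)stannane (Pd(PPh3)4, a zerovalent palladium catalyst, toluene, 100 °C) gives the 1-ethoxyvinyl compound F10. Brief hydrolysis with oxalic acid on wet silica gives the ring A methyl ketone F11. Claisen–Schmidt condensation of F11 with aldehyde 16 (KOH, EtOH/H2O, rt) gives 24.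

Step 16. During the aqueous stage, acetal cleavage may be accompanied by ketalization of the C4 carbonyl by the ring A and ring C phenols, or by addition of a phenol to an alkene. The fallback releases the phenols in two stages without water or acid; it sets out from 25 and comes back at 26. Et3SiOTf with 2,2'-bipyridyl in CH2Cl2 converts 25 into the octakis(triethylsilyl) ether of artonin C F12, which is isolated and then desilylated with Bu4NF buffered with AcOH in THF at 0 °C to give 26.

Further compounds
F1 | step 12 | ethyl (2E)-3-[3-bromo-2,6-bis(methoxymethoxy)phenyl]prop-2-enoate | CCOC(=O)/C=C/c1c(OCOC)ccc(Br)c1OCOC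
F2 | step 12 | (2E)-3-[3-bromo-2,6-bis(methoxymethoxy)phenyl]prop-2-en-1-ol | OC/C=C/c1c(OCOC)ccc(Br)c1OCOC
F3 | step 12 | (3S)-3-[2,4-bis(methoxymethoxy)phenyl]-5-methylhex-5-enoic acid | OC(=O)C[C@@H](c1ccc(OCOC)cc1OCOC)CC(C)=C
F4 | step 12 | (2E)-3-[3-bromo-2,6-bis(methoxymethoxy)phenyl]prop-2-en-1-yl (3S)-3-[2,4-bis(methoxymethoxy)phenyl]-5-methylhex-5-enoate | O=C(OC/C=C/c1c(OCOC)ccc(Br)c1OCOC)C[C@@H](c1ccc(OCOC)cc1OCOC)CC(C)=C
F5 | step 12 | (Z)-trimethylsilyl ketene acetal of F4 | C[Si](C)(C)O/C(OC/C=C/c1c(OCOC)ccc(Br)c1OCOC)=C\[C@@H](c1ccc(OCOC)cc1OCOC)CC(C)=C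
F6 | step 12 | trimethylsilyl (2R,3S)-3-[3-bromo-2,6-bis(methoxymethoxy)phenyl]-2-[(1S)-1-[2,4-bis(methoxymethoxy)phenyl]-3-methylbut-3-en-1-yl]pent-4-enoate | C=C[C@H](c1c(OCOC)ccc(Br)c1OCOC)[C@H](C(=O)O[Si](C)(C)C)[C@@H](c1ccc(OCOC)cc1OCOC)CC(C)=C
F7 | step 12 | (2R,3S)-3-[3-bromo-2,6-bis(methoxymethoxy)phenyl]-2-[(1S)-1-[2,4-bis(methoxymethoxy)phenyl]-3-methylbut-3-en-1-yl]pent-4-enoic acid | C=C[C@H](c1c(OCOC)ccc(Br)c1OCOC)[C@H](C(=O)O)[C@@H](c1ccc(OCOC)cc1OCOC)CC(C)=C
F8 | step 12 | (2R,3S)-3-[3-bromo-2,6-bis(methoxymethoxy)phenyl]-2-[(1S)-1-[2,4-bis(methoxymethoxy)phenyl]-3-methylbut-3-en-1-yl]pent-4-en-1-ol | C=C[C@H](c1c(OCOC)ccc(Br)c1OCOC)[C@H](CO)[C@@H](c1ccc(OCOC)cc1OCOC)CC(C)=C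
F9 | step 14 | neutral bromo carbinol from 20 and 21 (ring A brominated; 3S,4R,5S; carbinol epimers) | CC1=C[C@H](c2c(OCOC)ccc(Br)c2OCOC)[C@H](C(O)c2ccc(OCOC)c(/C=C/C(C)C)c2OCOC)[C@@H](c2ccc(OCOC)cc2OCOC)C1
F10 | step 14 | 1-ethoxyvinyl analogue of F9 (ring A carries C(OEt)=CH2 in place of Br) | CC1=C[C@H](c2c(OCOC)ccc(C(=C)OCC)c2OCOC)[C@H](C(O)c2ccc(OCOC)c(/C=C/C(C)C)c2OCOC)[C@@H](c2ccc(OCOC)cc2OCOC)C1
F11 | step 14 | ring A methyl ketone (acetyl in place of Br in F9) | CC1=C[C@H](c2c(OCOC)ccc(C(C)=O)c2OCOC)[C@H](C(O)c2ccc(OCOC)c(/C=C/C(C)C)c2OCOC)[C@@H](c2ccc(OCOC)cc2OCOC)C1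
F12 | step 16 | octakis-O-(triethylsilyl)artonin C | CC1=C[C@H](c2c(O[Si](CC)(CC)CC)ccc(C(=O)/C=C/c3ccc(O[Si](CC)(CC)CC)cc3O[Si](CC)(CC)CC)c2O[Si](CC)(CC)CC)[C@H](C(=O)c2ccc(O[Si](CC)(CC)CC)c(/C=C/C(C)C)c2O[Si](CC)(CC)CC)[C@@H](c2ccc(O[Si](CC)(CC)CC)cc2O[Si](CC)(CC)CC)C1
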